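**Plan** (ent-kaurane locants: ring A = C1–C5, C10; lactone = C7(=O)–O–C20; ring C = C8, C9, C11–C14; ring D = C8, C13–C16; C17 = exocyclic CH2)
- Retrosynthesis: remove C17 and the silyl groups; cut C8–C9 and C11–C12 together, which opens the lactone ring and ring C and turns C11–O into C11–B; cut C8–C14 (ring D opens to a diazo keto ester); cut the C7–O ester bond to a ring-A diol and an itaconate-derived acyl unit.
- Enabling feature: C8 lies between the lactone carbonyl C7 and the ketone C15, so it carries an electrophilic tertiary radical. The C7–O–C20 ester ties it to C9 (6-exo), and C12 is an exocyclic methylene on ring D that the C11 radical reaches 6-endo, leaving a harmless bridgehead radical at C13.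
- Forward order: ring A from 4,4-dimethylcyclohexenone; ester link; ring D by carbenoid C–H insertion; lactone ring and ring C in one atom-transfer radical bicyclization; enone last.
- Stereochemistry: C1 by CBS reduction; C5 by silicon-tethered radical delivery cis to O1; C10 by Fráter–Seebach aldol anti to O1; C14 by a chiral dirhodium catalyst; C8, C9, C11 and C13 in the key step; 11-OH by stereoretentive C–B oxidation.

Key step: step 20

Assumption: Rh2(S-PTTL)4 is taken as the catalyst antipode that gives the C14 configuration drawn; if the sense is opposite, Rh2(R-PTTL)4 is used.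
Remark: C10 of 6–8 and C8 of 22 and 23 are not controlled because they are erased later (enolization, radical formation); C8 is drawn without a descriptor.

Step 1
Reactants: 1 4,4-dimethylcyclohex-2-en-1-one
Product: 2 2-iodo-4,4-dimethylcyclohex-2-en-1-one
Conditions: I2 (1.5 equiv), pyridine–CH2Cl2 (1:1), 0 °C → rt
Reagents that add atoms: iodine, II
Why: α-Iodination of the enone (pyridine conjugate addition, iodination, elimination) should give the iodoenone needed for asymmetric reduction and carbonylation; no stereocentre is formed.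

Step 2
Reactants: 2 2-iodo-4,4-dimethylcyclohex-2-en-1-one
Product: 3 (S)-2-iodo-4,4-dimethylcyclohex-2-en-1-ol
Conditions: (R)-2-methyl-CBS-oxazaborolidine (0.2 equiv), BH3·SMe2 (0.7 equiv), THF, −20 °C; MeOH quench
Reagents that add atoms: none
Why: Corey–Bakshi–Shibata reduction, with the iodoalkenyl arm as the large group, should give the (S)-carbinol with the (R)-catalyst and so fix C1 and the absolute configuration of ring A.

Step 3
Reactants: 3 (S)-2-iodo-4,4-dimethylcyclohex-2-en-1-ol
Product: 4 methyl (6S)-6-hydroxy-3,3-dimethylcyclohex-1-ene-1-carboxylate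
Conditions: Pd(OAc)2 (5 mol %), PPh3 (10 mol %), CO (1 atm), MeOH (10 equiv), Et3N (2 equiv), DMF, 60 °C
Reagents that add atoms: carbon monoxide, [C-]#[O+]; methanol, CO
Why: Palladium-catalysed alkoxycarbonylation of the alkenyl iodide should install C20 as an ester that activates the alkene for the radical step; C1 is untouched.

Step 4
Reactants: 4 methyl (6S)-6-hydroxy-3,3-dimethylcyclohex-1-ene-1-carboxylate
Product: 5 methyl (6S)-6-{[(bromomethyl)dimethylsilyl]oxy}-3,3-dimethylcyclohex-1-ene-1-carboxylate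
Conditions: ClSiMe2CH2Br (1.2 equiv), Et3N (1.5 equiv), DMAP (5 mol %), CH2Cl2, 0 °C
Reagents that add atoms: (bromomethyl)chlorodimethylsilane, C[Si](C)(Cl)CBr
Why: Silylation of the allylic alcohol attaches the radical precursor to O1 as a temporary silicon tether.

Step 5
Reactants: 5 methyl (6S)-6-{[(bromomethyl)dimethylsilyl]oxy}-3,3-dimethylcyclohex-1-ene-1-carboxylate
Product: 7 methyl 2-hydroxy-6-(hydroxymethyl)-5,5-dimethylcyclohexane-1-carboxylate (OH cis to CH2OH; ester trans), via bicyclic siloxane 6 (not isolated)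
Conditions: Bu3SnH (1.3 equiv, syringe pump), AIBN (0.1 equiv), PhH (0.02 M), 80 °C; then KF, KHCO3, 30% H2O2, THF–MeOH, rt
Reagents that add atoms: hydrogen peroxide, OO
Why: Silicon-tethered radical cyclization (the α-silyl radical closes 6-endo on the β-carbon of the enoate, which is polarity-matched and favoured by the substituted proximal carbon) delivers C6 to C5 on the face of O1, and Tamao–Fleming oxidation turns C–Si into C–OH with retention; the C10 hydrogen is erased in step 7.

Step 6
Reactants: 7 methyl 2-hydroxy-6-(hydroxymethyl)-5,5-dimethylcyclohexane-1-carboxylate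
Product: 8 methyl 6-{[(tert-butyldimethylsilyl)oxy]methyl}-2-hydroxy-5,5-dimethylcyclohexane-1-carboxylate
Conditions: TBSCl (1.05 equiv), imidazole (2 equiv), CH2Cl2, 0 °C
Reagents that add atoms: tert-butyldimethylsilyl chloride, CC(C)(C)[Si](C)(C)Cl
Why: Silylation should select the primary over the hindered secondary hydroxyl, protecting O6 and leaving the β-hydroxy ester for the next step.

Step 7
Reactants: 8 methyl 6-{[(tert-butyldimethylsilyl)oxy]methyl}-2-hydroxy-5,5-dimethylcyclohexane-1-carboxylate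
Product: 9 methyl 6-{[(tert-butyldimethylsilyl)oxy]methyl}-2-hydroxy-1-(hydroxymethyl)-5,5-dimethylcyclohexane-1-carboxylate (new CH2OH trans to 2-OH)
Conditions: LiN(iPr)2 (2.3 equiv), THF, −78 → −20 °C; then CH2O (gas, from cracked paraformaldehyde), −78 °C; NH4Cl quench
Reagents that add atoms: formaldehyde, C=O
Why: Fráter–Seebach reaction: the lithium-chelated alkoxide–enolate dianion should take up formaldehyde on the face anti to O1 and to the C5 side chain, creating quaternary C10 with C9 trans and the ester (C20) cis to O1.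

Step 8
Reactants: 9 methyl 6-{[(tert-butyldimethylsilyl)oxy]methyl}-2-hydroxy-1-(hydroxymethyl)-5,5-dimethylcyclohexane-1-carboxylate
Product: 10 methyl 6-{[(tert-butyldimethylsilyl)oxy]methyl}-1-formyl-2-hydroxy-5,5-dimethylcyclohexane-1-carboxylate
Conditions: TEMPO (0.1 equiv), PhI(OAc)2 (1.2 equiv), CH2Cl2, rt
Reagents that add atoms: none
Why: Oxoammonium (TEMPO) oxidation should select the primary alcohol over the hindered secondary one and gives a non-enolizable aldehyde; no stereocentre changes.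

Step 9
Reactants: 10 methyl 6-{[(tert-butyldimethylsilyl)oxy]methyl}-1-formyl-2-hydroxy-5,5-dimethylcyclohexane-1-carboxylate
Product: 11 methyl 6-{[(tert-butyldimethylsilyl)oxy]methyl}-2-hydroxy-5,5-dimethyl-1-[(E)-2-(4,4,5,5-tetramethyl-1,3,2-dioxaborolan-2-yl)ethenyl]cyclohexane-1-carboxylate
Conditions: Cl2CHB(pin) (2 equiv), CrCl2 (8 equiv), LiI (4 equiv), THF, rt
Reagents that add atoms: 2-(dichloromethyl)-4,4,5,5-tetramethyl-1,3,2-dioxaborolane, ClC(Cl)B1OC(C)(C)C(C)(C)O1
Why: Takai–Utimoto olefination with the geminal dichromium reagent should convert the hindered aldehyde into the (E)-alkenyl boronate (C9=C11) and tolerates the ester and free hydroxyl.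

Step 10
Reactants: 11 methyl 6-{[(tert-butyldimethylsilyl)oxy]methyl}-2-hydroxy-5,5-dimethyl-1-[(E)-2-(4,4,5,5-tetramethyl-1,3,2-dioxaborolan-2-yl)ethenyl]cyclohexane-1-carboxylate
Product: 12 ring-A diol (C20–OH and C1–OH free; C6–OTBS; alkenyl boronate on C10)
Conditions: iBu2AlH (4 equiv), CH2Cl2, −78 → −40 °C; Rochelle salt work-up
Reagents that add atoms: none
Why: Hydride reduction of the ester to the primary alcohol C20–OH; the pinacol boronate and silyl ether should survive at low temperature.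

Step 11
Reactants: 13 4-methyl hydrogen itaconate
Product: 14 methyl 3-(hydroxymethyl)but-3-enoate
Conditions: BH3·SMe2 (1.1 equiv), THF, 0 °C
Reagents that add atoms: none
Why: Borane reduces the free carboxylic acid chemoselectively in the presence of the ester, giving the C14 carbinol of the side chain.

Step 12
Reactants: 14 methyl 3-(hydroxymethyl)but-3-enoate
Product: 15 methyl 3-{[(tert-butyldimethylsilyl)oxy]methyl}but-3-enoate
Conditions: TBSCl, imidazole, CH2Cl2, 0 °C
Reagents that add atoms: tert-butyldimethylsilyl chloride, CC(C)(C)[Si](C)(C)Cl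
Why: Standard silylation protects O14 and prevents lactonization.

Step 13
Reactants: 15 methyl 3-{[(tert-butyldimethylsilyl)oxy]methyl}but-3-enoate
Product: 16 3-{[(tert-butyldimethylsilyl)oxy]methyl}but-3-enoic acid
Conditions: LiOH·H2O, THF–H2O, 0 °C; then cold 0.5 M HCl to pH 4
Reagents that add atoms: lithium hydroxide, [Li+].[OH-]
Why: Mild saponification at 0 °C should give the β,γ-unsaturated acid without moving the double bond into conjugation.

Step 14
Reactants: 16 3-{[(tert-butyldimethylsilyl)oxy]methyl}but-3-enoic acid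
Product: 17 acyl Meldrum's acid (enol form)
Conditions: Meldrum's acid (1.1 equiv), DCC (1.1 equiv), DMAP (1.2 equiv), CH2Cl2, 0 °C → rt
Reagents that add atoms: Meldrum's acid, CC1(C)OC(=O)CC(=O)O1
Why: Carbodiimide C-acylation of Meldrum's acid gives a storable acylketene precursor that brings in C7 and C8.

Step 15
Reactants: 12 ring-A diol; 17 acyl Meldrum's acid
Product: 19 β-keto ester (C20 ester of 5-{[(tert-butyldimethylsilyl)oxy]methyl}-3-oxohex-5-enoic acid; C1–OH free), via acylketene 18 (not isolated)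
Conditions: PhMe, 80 °C (1.05 equiv of 17)
Reagents that add atoms: none
Why: Thermal retro-[4+2] fragmentation of the acyl Meldrum's acid gives an acylketene that the primary neopentyl C20–OH should capture in preference to the secondary C1–OH flanked by the quaternary C10.

Step 16
Reactants: 19 β-keto ester
Product: 20 α-diazo-β-keto ester
Conditions: 4-acetamidobenzenesulfonyl azide (1.2 equiv), Et3N (2 equiv), MeCN, 0 °C → rt
Reagents that add atoms: 4-acetamidobenzenesulfonyl azide, CC(=O)Nc1ccc(cc1)S(=O)(=O)N=[N+]=[N-]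
Why: Regitz diazo transfer to the active methylene C8; the enolate forms at C8, which keeps the β,γ-alkene out of conjugation.

Step 17
Reactants: 20 α-diazo-β-keto ester
Product: 21 α-diazo-β-keto ester C1 acetate
Conditions: Ac2O (3 equiv), pyridine, DMAP (0.1 equiv), CH2Cl2, rt
Reagents that add atoms: acetic anhydride, CC(=O)OC(C)=O
Why: Acetylation of the only free hydroxyl installs the C1 acetate of the target at a stage where C8 has no acidic hydrogen.

Step 18
Reactants: 21 α-diazo-β-keto ester C1 acetate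
Product: 22 ring-D β-keto ester (C20 ester of 5-[(tert-butyldimethylsilyl)oxy]-4-methylidene-2-oxocyclopentane-1-carboxylic acid)
Conditions: Rh2(S-PTTL)4 (2 mol %), CH2Cl2, 0 °C
Reagents that add atoms: none
Why: Intramolecular 1,5 C–H insertion of the rhodium carbenoid into the C14 methylene (allylic and α to oxygen, on the ketone arm) should close the cyclopentanone C8–C14, with the chiral carboxylate catalyst selecting one diastereotopic C14–H; C8 stays labile.

Step 19
Reactants: 22 ring-D β-keto ester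
Product: 23 C8 bromide of 22
Conditions: NBS (1.05 equiv), CH2Cl2, 0 °C
Reagents that add atoms: N-bromosuccinimide, O=C1CCC(=O)N1Br
Why: Electrophilic bromination of the β-keto ester enol gives the radical precursor and removes the acidic C8–H, which shuts off loss of the C14 silyloxy group.

Step 20
Reactants: 23 C8 bromide
Product: 24 pentacyclic bridgehead bromide (11-Bpin, 13-Br)
Conditions: CuBr (0.3 equiv), tris(2-pyridylmethyl)amine (0.3 equiv), PhMe (0.01 M), 80 °C
Reagents that add atoms: none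
Why: Monovalent copper abstracts bromine from C8; the electrophilic tertiary radical adds through the C7–O–C20 ester to C9 of the alkenyl boronate (6-exo-trig, closing the δ-lactone), the α-boryl radical at C11 adds to the exocyclic C12 methylene of ring D (6-endo-trig, closing ring C and the bicyclo[3.2.1]octane), and the bridgehead C13 radical takes bromine back from CuBr2 (divalent copper), so C8–C9 and C11–C12 form in one event. The closest known reaction type is copper-catalysed atom-transfer radical cyclization of α-halo-1,3-dicarbonyl esters onto alkenes, combined with radical addition to alkenyl boronic esters. C8 should be set by attack on the radical face anti to the C14 silyloxy group; C9 by a chair-like 6-exo transition state with the alkenyl boronate and the C5 arm of ring A equatorial; C11 by closure with boron anti to the quaternary C10; C13 is a bridgehead fixed by the ring. Regioselectivity needs attack at C9 and at C12: boron stabilises the radical at C11, and 5-exo attack at the fully substituted C13 would give a strained norbornane with a primary radical. Chemoselectivity needs the C11 radical to cyclize before it is quenched: an α-boryl radical is not easily oxidised, and any α-bromo boronate formed re-enters the cycle.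

Step 21
Reactants: 24 pentacyclic bridgehead bromide
Product: 25 pentacyclic boronate (13-H)
Conditions: Bu3SnH (1.5 equiv), AIBN (0.1 equiv), PhMe, 90 °C
Reagents that add atoms: none
Why: Radical chain reduction removes the bridgehead bromine; the C13 configuration is fixed by the bicycle.

Step 22
Reactants: 25 pentacyclic boronate
Product: 26 11-alcohol
Conditions: NaBO3·4H2O (5 equiv), THF–H2O (1:1), rt
Reagents that add atoms: sodium perborate, [Na+].[O-]OB=O
Why: Perborate oxidation of the C–B bond (1,2-shift from boron to oxygen) proceeds with retention and should give the 11-OH configuration of the target; the mild medium spares the acetate and the non-enolizable β-keto lactone.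

Step 23
Reactants: 26 11-alcohol
Product: 30 protected enone (11-OTMS; 6- and 14-OTBS), via bis-silyl enol ether 27 (not isolated), via Mannich base 28 (not isolated), via methiodide 29 (not isolated)
Conditions: TMSOTf (2.5 equiv), Et3N (4 equiv), CH2Cl2, 0 °C; then Me2N=CH2+ I− (1.5 equiv), rt; then MeI (10 equiv); then DBU (3 equiv), rt
Reagents that add atoms: trimethylsilyl trifluoromethanesulfonate, C[Si](C)(C)OS(=O)(=O)C(F)(F)F; N,N-dimethylmethyleneiminium iodide, C=[N+](C)C.[I-]
Why: Soft enolization can only go towards C16 (C8 is quaternary) and also masks O11; Mannich reaction of the silyl enol ether with Eschenmoser's salt, N-methylation and E1cB elimination should give the C16 exocyclic methylene.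

Step 24
Reactants: 30 protected enone
Product: 31 CNP0225182.1 (target)
Conditions: HF·pyridine, THF–pyridine, 0 °C → rt
Reagents that add atoms: none
Why: Fluoride-mediated global desilylation under mildly acidic conditions frees the 6-, 11- and 14-hydroxyls without touching the acetate, the lactone or the enone.

**Compound list**
1 | 4,4-dimethylcyclohex-2-en-1-one | CC1(C)CCC(=O)C=C1 | starting material
2 | 2-iodo-4,4-dimethylcyclohex-2-en-1-one | CC1(C)CCC(=O)C(I)=C1 | intermediate
3 | (S)-2-iodo-4,4-dimethylcyclohex-2-en-1-ol | O[C@H]1CCC(C)(C)C=C1I | intermediate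
4 | methyl (6S)-6-hydroxy-3,3-dimethylcyclohex-1-ene-1-carboxylate | O[C@H]1CCC(C)(C)C=C1C(=O)OC | intermediate
5 | methyl (6S)-6-{[(bromomethyl)dimethylsilyl]oxy}-3,3-dimethylcyclohex-1-ene-1-carboxylate | BrC[Si](C)(C)O[C@H]1CCC(C)(C)C=C1C(=O)OC | intermediate
6 | bicyclic siloxane: methyl 3,3,6,6-tetramethyl-2-oxa-3-silabicyclo[3.3.1]nonane-9-carboxylate (ester on the face away from the O–Si–CH2 bridge) | COC(=O)[C@@H]1[C@@H]2CCC(C)(C)[C@H]1C[Si](C)(C)O2 | intermediate (not isolated)
7 | methyl 2-hydroxy-6-(hydroxymethyl)-5,5-dimethylcyclohexane-1-carboxylate (2-OH and 6-CH2OH cis; ester trans to both) | COC(=O)[C@@H]1[C@@H](O)CCC(C)(C)[C@H]1CO | intermediate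
8 | methyl 6-{[(tert-butyldimethylsilyl)oxy]methyl}-2-hydroxy-5,5-dimethylcyclohexane-1-carboxylate (configuration as 7) | COC(=O)[C@@H]1[C@@H](O)CCC(C)(C)[C@H]1CO[Si](C)(C)C(C)(C)C | intermediate
9 | methyl 6-{[(tert-butyldimethylsilyl)oxy]methyl}-2-hydroxy-1-(hydroxymethyl)-5,5-dimethylcyclohexane-1-carboxylate (1-CH2OH trans to 2-OH and to the 6-substituent) | COC(=O)[C@@]1(CO)[C@@H](O)CCC(C)(C)[C@H]1CO[Si](C)(C)C(C)(C)C | intermediate
10 | methyl 6-{[(tert-butyldimethylsilyl)oxy]methyl}-1-formyl-2-hydroxy-5,5-dimethylcyclohexane-1-carboxylate | COC(=O)[C@@]1(C=O)[C@@H](O)CCC(C)(C)[C@H]1CO[Si](C)(C)C(C)(C)C | intermediate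
11 | methyl 6-{[(tert-butyldimethylsilyl)oxy]methyl}-2-hydroxy-5,5-dimethyl-1-[(E)-2-(4,4,5,5-tetramethyl-1,3,2-dioxaborolan-2-yl)ethenyl]cyclohexane-1-carboxylate | COC(=O)[C@@]1(/C=C/B2OC(C)(C)C(C)(C)O2)[C@@H](O)CCC(C)(C)[C@H]1CO[Si](C)(C)C(C)(C)C | intermediate
12 | ring-A diol: {6-{[(tert-butyldimethylsilyl)oxy]methyl}-2-hydroxy-5,5-dimethyl-1-[(E)-2-(pinacolatoboryl)ethenyl]cyclohexyl}methanol (C20–OH, C1–OH and C6 on one face; alkenyl on the other) | OC[C@@]1(/C=C/B2OC(C)(C)C(C)(C)O2)[C@@H](O)CCC(C)(C)[C@H]1CO[Si](C)(C)C(C)(C)C | intermediate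
13 | 4-methyl hydrogen itaconate (2-methylidenebutanedioic acid 4-methyl ester) | C=C(CC(=O)OC)C(=O)O | starting material
14 | methyl 3-(hydroxymethyl)but-3-enoate | C=C(CO)CC(=O)OC | intermediate
15 | methyl 3-{[(tert-butyldimethylsilyl)oxy]methyl}but-3-enoate | C=C(CO[Si](C)(C)C(C)(C)C)CC(=O)OC | intermediate
16 | 3-{[(tert-butyldimethylsilyl)oxy]methyl}but-3-enoic acid | C=C(CO[Si](C)(C)C(C)(C)C)CC(=O)O | intermediate
17 | acyl Meldrum's acid: 5-(3-{[(tert-butyldimethylsilyl)oxy]methyl}-1-hydroxybut-3-enylidene)-2,2-dimethyl-1,3-dioxane-4,6-dione | C=C(CO[Si](C)(C)C(C)(C)C)CC(O)=C1C(=O)OC(C)(C)OC1=O | intermediate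
18 | acylketene: 5-{[(tert-butyldimethylsilyl)oxy]methyl}hexa-1,5-diene-1,3-dione | C=C(CO[Si](C)(C)C(C)(C)C)CC(=O)C=C=O | intermediate (not isolated)
19 | β-keto ester: C20 ester of 12 with 5-{[(tert-butyldimethylsilyl)oxy]methyl}-3-oxohex-5-enoic acid | C=C(CO[Si](C)(C)C(C)(C)C)CC(=O)CC(=O)OC[C@@]1(/C=C/B2OC(C)(C)C(C)(C)O2)[C@@H](O)CCC(C)(C)[C@H]1CO[Si](C)(C)C(C)(C)C | intermediate
20 | α-diazo-β-keto ester (2-diazo analogue of 19) | C=C(CO[Si](C)(C)C(C)(C)C)CC(=O)C(=[N+]=[N-])C(=O)OC[C@@]1(/C=C/B2OC(C)(C)C(C)(C)O2)[C@@H](O)CCC(C)(C)[C@H]1CO[Si](C)(C)C(C)(C)C | intermediate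
21 | C1 acetate of 20 | C=C(CO[Si](C)(C)C(C)(C)C)CC(=O)C(=[N+]=[N-])C(=O)OC[C@@]1(/C=C/B2OC(C)(C)C(C)(C)O2)[C@@H](OC(C)=O)CCC(C)(C)[C@H]1CO[Si](C)(C)C(C)(C)C | intermediate
22 | ring-D β-keto ester: C20 ester of 5-[(tert-butyldimethylsilyl)oxy]-4-methylidene-2-oxocyclopentane-1-carboxylic acid (C14 as drawn; C8 labile) | C=C1CC(=O)C(C(=O)OC[C@@]2(/C=C/B3OC(C)(C)C(C)(C)O3)[C@@H](OC(C)=O)CCC(C)(C)[C@H]2CO[Si](C)(C)C(C)(C)C)[C@@H]1O[Si](C)(C)C(C)(C)C | intermediate
23 | C8 bromide of 22 (1-bromo-2-oxocyclopentane-1-carboxylate; either C8 epimer) | C=C1CC(=O)C(Br)(C(=O)OC[C@@]2(/C=C/B3OC(C)(C)C(C)(C)O3)[C@@H](OC(C)=O)CCC(C)(C)[C@H]2CO[Si](C)(C)C(C)(C)C)[C@@H]1O[Si](C)(C)C(C)(C)C | intermediate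
24 | pentacyclic bridgehead bromide: 1-acetoxy-13-bromo-6,14-bis(tert-butyldimethylsilyloxy)-15-oxo-11-(pinacolatoboryl)-6,7-seco-ent-kauran-7,20-olide | C1C(=O)[C@@]23C(=O)OC[C@]4([C@@H](OC(C)=O)CCC(C)(C)[C@H]4CO[Si](C)(C)C(C)(C)C)[C@@H]2[C@@H](B5OC(C)(C)C(C)(C)O5)C[C@]1(Br)[C@H]3O[Si](C)(C)C(C)(C)C | intermediate
25 | pentacyclic boronate (13-H analogue of 24) | C1C(=O)[C@@]23C(=O)OC[C@]4([C@@H](OC(C)=O)CCC(C)(C)[C@H]4CO[Si](C)(C)C(C)(C)C)[C@@H]2[C@@H](B5OC(C)(C)C(C)(C)O5)C[C@@H]1[C@H]3O[Si](C)(C)C(C)(C)C | intermediate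
26 | 11-alcohol: 1-acetoxy-6,14-bis(tert-butyldimethylsilyloxy)-11-hydroxy-15-oxo-6,7-seco-ent-kauran-7,20-olide | C1C(=O)[C@@]23C(=O)OC[C@]4([C@@H](OC(C)=O)CCC(C)(C)[C@H]4CO[Si](C)(C)C(C)(C)C)[C@@H]2[C@@H](O)C[C@@H]1[C@H]3O[Si](C)(C)C(C)(C)C | intermediate
27 | bis-silyl enol ether (11-OTMS; C15=C16 trimethylsilyl enol ether) | C1=C(O[Si](C)(C)C)[C@@]23C(=O)OC[C@]4([C@@H](OC(C)=O)CCC(C)(C)[C@H]4CO[Si](C)(C)C(C)(C)C)[C@@H]2[C@@H](O[Si](C)(C)C)C[C@@H]1[C@H]3O[Si](C)(C)C(C)(C)C | intermediate (not isolated)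
28 | Mannich base (16-dimethylaminomethyl 15-ketone; 11-OTMS) | CN(C)CC1C(=O)[C@@]23C(=O)OC[C@]4([C@@H](OC(C)=O)CCC(C)(C)[C@H]4CO[Si](C)(C)C(C)(C)C)[C@@H]2[C@@H](O[Si](C)(C)C)C[C@@H]1[C@H]3O[Si](C)(C)C(C)(C)C | intermediate (not isolated)
29 | methiodide of 28 | C[N+](C)(C)CC1C(=O)[C@@]23C(=O)OC[C@]4([C@@H](OC(C)=O)CCC(C)(C)[C@H]4CO[Si](C)(C)C(C)(C)C)[C@@H]2[C@@H](O[Si](C)(C)C)C[C@@H]1[C@H]3O[Si](C)(C)C(C)(C)C.[I-] | intermediate (not isolated)
30 | protected enone: 1-acetoxy-6,14-bis(tert-butyldimethylsilyloxy)-11-(trimethylsilyloxy)-15-oxo-6,7-seco-ent-kaur-16-en-7,20-olide | C=C1C(=O)[C@@]23C(=O)OC[C@]4([C@@H](OC(C)=O)CCC(C)(C)[C@H]4CO[Si](C)(C)C(C)(C)C)[C@@H]2[C@@H](O[Si](C)(C)C)C[C@@H]1[C@H]3O[Si](C)(C)C(C)(C)C | intermediate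
31 | CNP0225182.1: 1-acetoxy-6,11,14-trihydroxy-15-oxo-6,7-seco-ent-kaur-16-en-7,20-olide (configuration as in the SMILES) | C=C1C(=O)[C@@]23C(=O)OC[C@]4([C@@H](OC(C)=O)CCC(C)(C)[C@H]4CO)[C@@H]2[C@@H](O)C[C@@H]1[C@H]3O | target

**Step count:** 24 steps in total; longest linear sequence 20 steps (steps 1–10 and 15–24).

**Steps most likely to fail**

1. Step 20 (radical bicyclization). What may go wrong: poor facial selectivity at C11 in the second ring closure, so that boron is delivered equatorial and the 11-epimer results. (The first closure is also congested; if it does not occur, 22 is recovered after debromination.) Fallback: set C11 by reagent-controlled ketone reduction instead. It sets out from 25, carried as the C11 mixture. TBSOTf and Et3N convert the C15 ketone into its only possible silyl enol ether F1. NaBO3 oxidation gives the 11-alcohols F2, and Dess–Martin periodinane (NaHCO3 buffer) gives the 11-ketone F3, the only ketone present while C15 is masked. NaBH4 (or LiBH(sBu)3) at −78 °C should attack from the face away from the C15–C16 bridge and give the 11-alcohol F4 with the configuration of 26. TMSOTf and Et3N give the 11-trimethylsilyl ether F5, and Eschenmoser's salt then gives Mannich base 28, where the route is rejoined.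

2. Step 18 (carbenoid C–H insertion). What may go wrong: diversion of the carbenoid into cyclopropanation of the alkenyl boronate across the ester tether, or weak catalyst control at C14 on the large chiral ester. Fallback: form ring D on a simple ester and attach it afterwards. It sets out from 17. Heating with tert-butanol in toluene gives the tert-butyl β-keto ester F6; diazo transfer gives the diazo ester F7; Rh2(S-PTTL)4 gives the tert-butyl cyclopentanone carboxylate F8, with C14 set by the catalyst alone. Thermolysis of F8 with diol 12 in toluene at 110 °C (acylketene, loss of tert-butanol) gives the hydroxy keto ester F9. NBS gives the bromide F10, and Ac2O, pyridine and DMAP at 0 °C give 23, where the route is rejoined.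

3. Step 15 (acylketene esterification). What may go wrong: loss of chemoselectivity between the primary C20–OH and the secondary C1–OH, giving wrong-site or double acylation. Fallback: differentiate the two hydroxyls by protection before the ester is reduced. It sets out from 11. TESOTf and 2,6-lutidine give the triethylsilyl ether F11; iBu2AlH gives the mono-alcohol F12; heating with 17 gives the β-keto ester F13; diazo transfer gives the diazo ester F14. PPTS in MeOH at 0 °C removes the triethylsilyl group selectively and gives 20, where the route is rejoined.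

**Further compounds**
F1 | step 20 | C15 tert-butyldimethylsilyl enol ether of 25 (C11 either configuration) | C1=C(O[Si](C)(C)C(C)(C)C)[C@@]23C(=O)OC[C@]4([C@@H](OC(C)=O)CCC(C)(C)[C@H]4CO[Si](C)(C)C(C)(C)C)[C@@H]2C(B5OC(C)(C)C(C)(C)O5)C[C@@H]1[C@H]3O[Si](C)(C)C(C)(C)C
F2 | step 20 | 11-alcohols with C15 silyl enol ether (C11 either configuration) | C1=C(O[Si](C)(C)C(C)(C)C)[C@@]23C(=O)OC[C@]4([C@@H](OC(C)=O)CCC(C)(C)[C@H]4CO[Si](C)(C)C(C)(C)C)[C@@H]2C(O)C[C@@H]1[C@H]3O[Si](C)(C)C(C)(C)C
F3 | step 20 | 11-ketone with C15 silyl enol ether | C1=C(O[Si](C)(C)C(C)(C)C)[C@@]23C(=O)OC[C@]4([C@@H](OC(C)=O)CCC(C)(C)[C@H]4CO[Si](C)(C)C(C)(C)C)[C@@H]2C(=O)C[C@@H]1[C@H]3O[Si](C)(C)C(C)(C)C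
F4 | step 20 | 11-alcohol (configuration of 26) with C15 silyl enol ether | C1=C(O[Si](C)(C)C(C)(C)C)[C@@]23C(=O)OC[C@]4([C@@H](OC(C)=O)CCC(C)(C)[C@H]4CO[Si](C)(C)C(C)(C)C)[C@@H]2[C@@H](O)C[C@@H]1[C@H]3O[Si](C)(C)C(C)(C)C
F5 | step 20 | 11-trimethylsilyl ether of F4 | C1=C(O[Si](C)(C)C(C)(C)C)[C@@]23C(=O)OC[C@]4([C@@H](OC(C)=O)CCC(C)(C)[C@H]4CO[Si](C)(C)C(C)(C)C)[C@@H]2[C@@H](O[Si](C)(C)C)C[C@@H]1[C@H]3O[Si](C)(C)C(C)(C)C
F6 | step 18 | tert-butyl 5-{[(tert-butyldimethylsilyl)oxy]methyl}-3-oxohex-5-enoate | C=C(CO[Si](C)(C)C(C)(C)C)CC(=O)CC(=O)OC(C)(C)C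
F7 | step 18 | tert-butyl 2-diazo-5-{[(tert-butyldimethylsilyl)oxy]methyl}-3-oxohex-5-enoate | C=C(CO[Si](C)(C)C(C)(C)C)CC(=O)C(=[N+]=[N-])C(=O)OC(C)(C)C
F8 | step 18 | tert-butyl 5-[(tert-butyldimethylsilyl)oxy]-4-methylidene-2-oxocyclopentane-1-carboxylate | C=C1CC(=O)C(C(=O)OC(C)(C)C)[C@@H]1O[Si](C)(C)C(C)(C)C
F9 | step 18 | C1-hydroxy analogue of 22 | C=C1CC(=O)C(C(=O)OC[C@@]2(/C=C/B3OC(C)(C)C(C)(C)O3)[C@@H](O)CCC(C)(C)[C@H]2CO[Si](C)(C)C(C)(C)C)[C@@H]1O[Si](C)(C)C(C)(C)C
F10 | step 18 | C1-hydroxy analogue of 23 | C=C1CC(=O)C(Br)(C(=O)OC[C@@]2(/C=C/B3OC(C)(C)C(C)(C)O3)[C@@H](O)CCC(C)(C)[C@H]2CO[Si](C)(C)C(C)(C)C)[C@@H]1O[Si](C)(C)C(C)(C)C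
F11 | step 15 | C1 triethylsilyl ether of 11 | COC(=O)[C@@]1(/C=C/B2OC(C)(C)C(C)(C)O2)[C@@H](O[Si](CC)(CC)CC)CCC(C)(C)[C@H]1CO[Si](C)(C)C(C)(C)C
F12 | step 15 | C1 triethylsilyl ether of 12 | OC[C@@]1(/C=C/B2OC(C)(C)C(C)(C)O2)[C@@H](O[Si](CC)(CC)CC)CCC(C)(C)[C@H]1CO[Si](C)(C)C(C)(C)C
F13 | step 15 | C1 triethylsilyl ether of 19 | C=C(CO[Si](C)(C)C(C)(C)C)CC(=O)CC(=O)OC[C@@]1(/C=C/B2OC(C)(C)C(C)(C)O2)[C@@H](O[Si](CC)(CC)CC)CCC(C)(C)[C@H]1CO[Si](C)(C)C(C)(C)C
F14 | step 15 | C1 triethylsilyl ether of 20 | C=C(CO[Si](C)(C)C(C)(C)C)CC(=O)C(=[N+]=[N-])C(=O)OC[C@@]1(/C=C/B2OC(C)(C)C(C)(C)O2)[C@@H](O[Si](CC)(CC)CC)CCC(C)(C)[C@H]1CO[Si](C)(C)C(C)(C)C
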